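**Plan**

- Retrosynthesis: the C1'–C6' bond of the ε ring is cut last, which opens that ring to the acyclic ψ end of the C40 alcohol 17. The chain is then cut at C11'=C12' and C11=C12 (two Wittig unions around a C10 dialdehyde) and at C6–C7 (ring sp2–alkyne bond, Sonogashira).
- Enabling feature (carotenoid numbering): the ε ring C1'–C6' holds the methine C6' between the gem-dimethyl carbon C1' and an unconjugated C4'=C5' alkene. This is the imprint of protonating a C1'=C2' alkene and letting C5'=C6' close on C1', so a lycopene ε-cyclase can write it from an open tail.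
- Forward: the hydroxy ring C1–C6 (bought as a chiral ketone) becomes an enol triflate, then the enyne C15 phosphonium salt. That salt plus the C10 dialdehyde gives a C25 aldehyde, and the ψ-C15 salt from pseudoionone completes the open-ended C40 chain 17. The ε ring closes last, enzymatically.
- Stereochemistry: C3 comes from (4R,6R)-4-hydroxy-2,2,6-trimethylcyclohexanone and is never touched. C6' (R) is set by the cyclase. Alkene geometry comes from E-configured building blocks and thermal Z→E relaxation of the two Wittig alkenes.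

Key step: step 10

Assumption: pseudoionone is used as its (3E,5E) isomer (commercial material enriched by fractional distillation), and the recombinant ε-cyclase is treated as a catalyst whose expression is not counted as a step.

**Route**

Step 1
Reactants: 1 (4R,6R)-4-hydroxy-2,2,6-trimethylcyclohexanone
Product: 2 (4R,6R)-4-(tert-butyldimethylsilyloxy)-2,2,6-trimethylcyclohexanone
Conditions: TBSCl, imidazole, DMF, rt
Reagents that add atoms: tert-butyldimethylsilyl chloride, CC(C)(C)[Si](C)(C)Cl
Why: Imidazole-promoted silyl ether formation should mask the secondary hydroxyl before enolate chemistry; C4 is not involved and C6 is flattened in the next step.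

Step 2
Reactants: 2 (4R,6R)-4-(tert-butyldimethylsilyloxy)-2,2,6-trimethylcyclohexanone
Product: 4 (4R)-4-(tert-butyldimethylsilyloxy)-2,6,6-trimethylcyclohex-1-en-1-yl trifluoromethanesulfonate, via lithium enolate 3 (not isolated)
Conditions: LiN(iPr)2, THF, −78 to 0 °C; PhNTf2, 0 °C to rt
Reagents that add atoms: N-phenylbis(trifluoromethanesulfonimide), O=S(=O)(N(c1ccccc1)S(=O)(=O)C(F)(F)F)C(F)(F)F
Why: C2 is quaternary, so deprotonation can occur only at C6, and O-sulfonylation of that enolate (enol triflate formation) should give the tetrasubstituted ring alkene as one regioisomer; the silyloxy group is γ to the carbonyl and cannot be eliminated.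

Step 3
Reactants: 4 (4R)-4-(tert-butyldimethylsilyloxy)-2,6,6-trimethylcyclohex-1-en-1-yl trifluoromethanesulfonate; 5 (2E)-3-methylpent-2-en-4-yn-1-ol
Product: 6 (2E)-5-[(4R)-4-(tert-butyldimethylsilyloxy)-2,6,6-trimethylcyclohex-1-en-1-yl]-3-methylpent-2-en-4-yn-1-ol
Conditions: Pd(PPh3)4 (cat.), CuI (cat.), Et3N, DMF, rt, Ar
Reagents that add atoms: none
Why: Sonogashira coupling of an enol triflate with a terminal alkyne should form the C6–C7 bond; the free primary alcohol is tolerated and the E alkene of 5 (later C9=C10) is carried over unchanged.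

Step 4
Reactants: 6 (2E)-5-[(4R)-4-(tert-butyldimethylsilyloxy)-2,6,6-trimethylcyclohex-1-en-1-yl]-3-methylpent-2-en-4-yn-1-ol
Product: 7 (2E)-5-[(4R)-4-hydroxy-2,6,6-trimethylcyclohex-1-en-1-yl]-3-methylpent-2-en-4-yn-1-ol
Conditions: Bu4NF, THF, rt
Reagents that add atoms: none
Why: Fluoride-driven cleavage of the silyl ether frees the C3 hydroxyl while the molecule is still robust; the later Wittig steps tolerate a free secondary alcohol.

Step 5
Reactants: 7 (2E)-5-[(4R)-4-hydroxy-2,6,6-trimethylcyclohex-1-en-1-yl]-3-methylpent-2-en-4-yn-1-ol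
Product: 8 [(2E)-5-[(4R)-4-hydroxy-2,6,6-trimethylcyclohex-1-en-1-yl]-3-methylpent-2-en-4-yn-1-yl]triphenylphosphonium bromide
Conditions: PPh3·HBr, MeOH, rt, dark; crystallisation
Reagents that add atoms: triphenylphosphine hydrobromide, [Br-].c1ccc(cc1)[PH+](c1ccccc1)c1ccccc1
Why: Only the primary allylic alcohol ionises under HBr and is captured at its unhindered terminus by the phosphine (phosphonium salt formation from an allylic alcohol); the secondary C3 hydroxyl is inert and crystallisation should remove any 2Z salt.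

Step 6
Reactants: 9 (3E,5E)-pseudoionone; 10 vinylmagnesium bromide
Product: 11 (4E,6E)-3,7,11-trimethyldodeca-1,4,6,10-tetraen-3-ol (racemic)
Conditions: CH2=CHMgBr, THF, −20 to 0 °C; aq. NH4Cl
Reagents that add atoms: none
Why: Grignard 1,2-addition to the dienone carbonyl should give the tertiary bis-allylic carbinol; its racemic centre is erased in the next step.

Step 7
Reactants: 11 (4E,6E)-3,7,11-trimethyldodeca-1,4,6,10-tetraen-3-ol
Product: 12 [(2E,4E,6E)-3,7,11-trimethyldodeca-2,4,6,10-tetraen-1-yl]triphenylphosphonium bromide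
Conditions: PPh3·HBr, MeOH, 0 °C to rt; crystallisation
Reagents that add atoms: triphenylphosphine hydrobromide, [Br-].c1ccc(cc1)[PH+](c1ccccc1)c1ccccc1
Why: Acid ionisation of the tertiary carbinol and phosphine capture at the primary end of the allyl cation (allylic transposition to the phosphonium salt) places the new alkene in conjugation with the diene; the 2E salt is expected to be the one that crystallises.

Step 8
Reactants: 8 acetylenic C15 phosphonium bromide; 13 (2E,4E,6E)-2,7-dimethylocta-2,4,6-trienedial
Product: 15 (3R)-3-hydroxy-7,8-didehydro-12'-apo-β-caroten-12'-al, via acetylenic C15 ylide 14 (not isolated)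
Conditions: NaOMe, MeOH/CH2Cl2, 0 °C to rt, 13 in excess, Ar, dark; then EtOH, 70 °C
Reagents that add atoms: none
Why: Wittig olefination of the allylic ylide with an excess of the symmetrical dialdehyde should stop at mono-olefination, helped by the lower electrophilicity of the longer polyenal product; the hindered 11Z alkene formed beside the E isomer should relax to E on warming.

Step 9
Reactants: 15 (3R)-3-hydroxy-7,8-didehydro-12'-apo-β-caroten-12'-al; 12 ψ-C15 phosphonium bromide
Product: 17 (3R)-7,8-didehydro-β,ψ-caroten-3-ol (all-E), via ψ-C15 ylide 16 (not isolated)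
Conditions: NaOMe, MeOH/CH2Cl2, rt, Ar, dark; then heptane/EtOH, 70 °C; crystallisation
Reagents that add atoms: none
Why: A second Wittig olefination forms C11'=C12' without touching the free hydroxyl or the enyne; the hindered 11'Z isomer should relax thermally and the all-E C40 compound is expected to crystallise.

Step 10
Reactants: 17 (3R)-7,8-didehydro-β,ψ-caroten-3-ol
Product: 18 (3R,6'R)-7,8-didehydro-β,ε-caroten-3-ol
Conditions: recombinant lycopene ε-cyclase (the panel hit that gives the 6'R product, transit peptide removed), 17 in phosphatidylcholine liposomes, FAD, NADPH, MES–KOH buffer pH 6.5, Ar, 30 °C, dark; CHCl3/MeOH extraction, chromatography, crystallisation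
Reagents that add atoms: none
Why: The cyclase, a flavoprotein that uses reduced FAD without net redox change, should fold the all-E ψ end of 17 into a chair and protonate C2' of the C1'=C2' alkene; C6' of the C5'=C6' alkene then bonds to the tertiary C1' cation and an active-site base removes a proton from C4' of the resulting C5' cation, leaving the unconjugated C4'=C5' alkene. The closest known reaction is the conversion of the ψ ends of lycopene and of monocyclic δ-carotene into ε rings by lycopene ε-cyclases; the enzyme chosen must accept a carotene that already carries a ring at its far end. Ring C1'–C6' closes in a 6-endo-trig cation–olefin mode, with both carbons of the attacking alkene inside the new ring. The one new stereocentre, C6', is set as R by the protein, which presents a single face of C6' to C1' and places its base at C4', not at C6' (proton loss there would give the β ring). The step needs reaction at one end only, one face at C6' and regioselective proton loss: the substrate secures the first because it has a single open ψ end and its hydroxy-enyne ring is already closed and far from the reacting terminus, while the other two are properties of the enzyme pocket that a mineral or Lewis acid could not reproduce without racemic, β-isomerised and polyene-scrambled material. Unreacted 17 has a longer chromophore and a different polarity, so it should separate cleanly and can be resubmitted.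

**Compound list**

1 | (4R,6R)-4-hydroxy-2,2,6-trimethylcyclohexanone | C[C@@H]1C[C@@H](O)CC(C)(C)C1=O | starting material
2 | (4R,6R)-4-(tert-butyldimethylsilyloxy)-2,2,6-trimethylcyclohexanone | C[C@@H]1C[C@@H](O[Si](C)(C)C(C)(C)C)CC(C)(C)C1=O | intermediate
3 | lithium (4R)-4-(tert-butyldimethylsilyloxy)-2,6,6-trimethylcyclohex-1-en-1-olate | [Li]OC1=C(C)C[C@@H](O[Si](C)(C)C(C)(C)C)CC1(C)C | intermediate
4 | (4R)-4-(tert-butyldimethylsilyloxy)-2,6,6-trimethylcyclohex-1-en-1-yl trifluoromethanesulfonate | FC(F)(F)S(=O)(=O)OC1=C(C)C[C@@H](O[Si](C)(C)C(C)(C)C)CC1(C)C | intermediate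
5 | (2E)-3-methylpent-2-en-4-yn-1-ol | C#C/C(C)=C/CO | starting material
6 | (2E)-5-[(4R)-4-(tert-butyldimethylsilyloxy)-2,6,6-trimethylcyclohex-1-en-1-yl]-3-methylpent-2-en-4-yn-1-ol | OC/C=C(\C)C#CC1=C(C)C[C@@H](O[Si](C)(C)C(C)(C)C)CC1(C)C | intermediate
7 | (2E)-5-[(4R)-4-hydroxy-2,6,6-trimethylcyclohex-1-en-1-yl]-3-methylpent-2-en-4-yn-1-ol | OC/C=C(\C)C#CC1=C(C)C[C@@H](O)CC1(C)C | intermediate
8 | [(2E)-5-[(4R)-4-hydroxy-2,6,6-trimethylcyclohex-1-en-1-yl]-3-methylpent-2-en-4-yn-1-yl]triphenylphosphonium bromide | [Br-].c1ccc(cc1)[P+](c1ccccc1)(c1ccccc1)C/C=C(\C)C#CC1=C(C)C[C@@H](O)CC1(C)C | intermediate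
9 | (3E,5E)-pseudoionone, (3E,5E)-6,10-dimethylundeca-3,5,9-trien-2-one | CC(C)=CCC/C(C)=C/C=C/C(C)=O | starting material
10 | vinylmagnesium bromide | C=C[Mg]Br | starting material
11 | (4E,6E)-3,7,11-trimethyldodeca-1,4,6,10-tetraen-3-ol (racemic) | CC(C)=CCC/C(C)=C/C=C/C(C)(O)C=C | intermediate
12 | [(2E,4E,6E)-3,7,11-trimethyldodeca-2,4,6,10-tetraen-1-yl]triphenylphosphonium bromide | CC(C)=CCC/C(C)=C/C=C/C(C)=C/C[P+](c1ccccc1)(c1ccccc1)c1ccccc1.[Br-] | intermediate
13 | (2E,4E,6E)-2,7-dimethylocta-2,4,6-trienedial | O=C/C(C)=C/C=C/C=C(C)/C=O | starting material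
14 | ylide of 8, triphenylphosphonium (2E)-5-[(4R)-4-hydroxy-2,6,6-trimethylcyclohex-1-en-1-yl]-3-methylpent-2-en-4-yn-1-ylide | c1ccc(cc1)[P+](c1ccccc1)(c1ccccc1)[CH-]/C=C(\C)C#CC1=C(C)C[C@@H](O)CC1(C)C | intermediate
15 | (3R)-3-hydroxy-7,8-didehydro-12'-apo-β-caroten-12'-al, (2E,4E,6E,8E,10E)-13-[(4R)-4-hydroxy-2,6,6-trimethylcyclohex-1-en-1-yl]-2,7,11-trimethyltrideca-2,4,6,8,10-pentaen-12-ynal | O=C/C(C)=C/C=C/C=C(C)/C=C/C=C(\C)C#CC1=C(C)C[C@@H](O)CC1(C)C | intermediate
16 | ylide of 12, triphenylphosphonium (2E,4E,6E)-3,7,11-trimethyldodeca-2,4,6,10-tetraen-1-ylide | CC(C)=CCC/C(C)=C/C=C/C(C)=C/[CH-][P+](c1ccccc1)(c1ccccc1)c1ccccc1 | intermediate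
17 | (3R)-7,8-didehydro-β,ψ-caroten-3-ol (all-E) | CC(C)=CCC/C(C)=C/C=C/C(C)=C/C=C/C(C)=C/C=C/C=C(C)/C=C/C=C(\C)C#CC1=C(C)C[C@@H](O)CC1(C)C | intermediate
18 | (3R,6'R)-7,8-didehydro-β,ε-caroten-3-ol (all-E) | CC1=CCCC(C)(C)[C@H]1/C=C/C(C)=C/C=C/C(C)=C/C=C/C=C(C)/C=C/C=C(\C)C#CC1=C(C)C[C@@H](O)CC1(C)C | target

**Count and risks**

Total step count: 10. Longest linear sequence: 8 steps (steps 1–5, 8, 9, 10; compounds 1 → 2 → 4 → 6 → 7 → 8 → 15 → 17 → 18).

Steps most likely to fail:

Step 10. The cyclase may bind the substrate unproductively because of the rigid hydroxy-enyne end, the water-insoluble polyene may not reach the membrane enzyme, or the polyene may be lost by oxidation during a long incubation. The fallback forms the same C1'–C6' bond chemically at the C13 stage and brings the ring in as a Wittig salt. It sets out from pseudoionone 9: cyclisation in 85 % H3PO4 should give racemic α-ionone F1, and preparative chromatography on a cellulose carbamate chiral phase should give (R)-α-ionone F2. Addition of vinylmagnesium bromide 10 would give 3-methyl-5-[(1R)-2,6,6-trimethylcyclohex-2-en-1-yl]penta-1,4-dien-3-ol F3, and PPh3·HBr in MeOH would convert it into the ε-C15 phosphonium bromide F4. Its ylide F5 (NaOMe, MeOH/CH2Cl2) would be condensed with the C25 aldehyde 15 in a Wittig reaction, and the sequence comes back to the route at target 18.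

Step 8. Both aldehyde groups of the dialdehyde may be olefinated, and Z isomers may accumulate at the new alkene. The fallback differentiates the two ends by protection and sets out from dialdehyde 13. One equivalent of 2,2-dimethylpropane-1,3-diol with a trace of TsOH should give the mono-acetal (2E,4E,6E)-7-(5,5-dimethyl-1,3-dioxan-2-yl)-2-methylocta-2,4,6-trienal F6. Wittig reaction with ylide 14 would give the C25 acetal F7, and mild hydrolysis (dilute oxalic acid, THF/H2O) would unmask the aldehyde, coming back to the route at 15.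

Step 5. Ionisation to the delocalised enynyl allyl cation may scramble the E geometry of the C2=C3 alkene (later C9=C10), or the cation may be trapped at the wrong position. The fallback avoids a free cation and sets out from silyl ether 6. Appel bromination (CBr4, PPh3, CH2Cl2, 0 °C) should give the allylic bromide F8 by direct displacement. PPh3 in ethyl acetate would give the silylated phosphonium bromide F9, and methanolysis of the silyl ether with a trace of HBr in MeOH comes back to the route at 8.

**Further compounds**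

F1 | step 10 | racemic α-ionone, (3E)-4-(2,6,6-trimethylcyclohex-2-en-1-yl)but-3-en-2-one | CC1=CCCC(C)(C)C1/C=C/C(C)=O
F2 | step 10 | (R)-α-ionone, (3E)-4-[(1R)-2,6,6-trimethylcyclohex-2-en-1-yl]but-3-en-2-one | CC1=CCCC(C)(C)[C@H]1/C=C/C(C)=O
F3 | step 10 | (4E)-3-methyl-5-[(1R)-2,6,6-trimethylcyclohex-2-en-1-yl]penta-1,4-dien-3-ol (both C3 epimers) | CC1=CCCC(C)(C)[C@H]1/C=C/C(C)(O)C=C
F4 | step 10 | [(2E,4E)-3-methyl-5-[(1R)-2,6,6-trimethylcyclohex-2-en-1-yl]penta-2,4-dien-1-yl]triphenylphosphonium bromide | CC1=CCCC(C)(C)[C@H]1/C=C/C(C)=C/C[P+](c1ccccc1)(c1ccccc1)c1ccccc1.[Br-]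
F5 | step 10 | ylide of F4, triphenylphosphonium (2E,4E)-3-methyl-5-[(1R)-2,6,6-trimethylcyclohex-2-en-1-yl]penta-2,4-dien-1-ylide | CC1=CCCC(C)(C)[C@H]1/C=C/C(C)=C/[CH-][P+](c1ccccc1)(c1ccccc1)c1ccccc1
F6 | step 8 | (2E,4E,6E)-7-(5,5-dimethyl-1,3-dioxan-2-yl)-2-methylocta-2,4,6-trienal | O=C/C(C)=C/C=C/C=C(C)/C1OCC(C)(C)CO1
F7 | step 8 | 5,5-dimethyl-1,3-dioxan-2-yl acetal of 15 at C12' | CC1(C)COC(OC1)/C(C)=C/C=C/C=C(C)/C=C/C=C(\C)C#CC2=C(C)C[C@@H](O)CC2(C)C
F8 | step 5 | (2E)-1-bromo-5-[(4R)-4-(tert-butyldimethylsilyloxy)-2,6,6-trimethylcyclohex-1-en-1-yl]-3-methylpent-2-en-4-yne | BrC/C=C(\C)C#CC1=C(C)C[C@@H](O[Si](C)(C)C(C)(C)C)CC1(C)C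
F9 | step 5 | [(2E)-5-[(4R)-4-(tert-butyldimethylsilyloxy)-2,6,6-trimethylcyclohex-1-en-1-yl]-3-methylpent-2-en-4-yn-1-yl]triphenylphosphonium bromide | [Br-].c1ccc(cc1)[P+](c1ccccc1)(c1ccccc1)C/C=C(\C)C#CC1=C(C)C[C@@H](O[Si](C)(C)C(C)(C)C)CC1(C)C
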